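**Retrosynthetic overview**

1. Target 14 is [(2R,3R,4R,5S)-2,5-bis(4-hydroxy-3,5-dimethoxyphenyl)oxolane-3,4-diyl]dimethanol; the end game from oxolane diester 10 is loss of one ester at C3, reduction of the other to CH2OH, and removal of the O-silyl and O-benzyl groups.
2. Key disconnection: the oxolane is cut at O1–C5 and at C2–C3. This gives O-benzylsyringaldehyde 2 (its C=O becomes C2–O1) and the cis donor–acceptor cyclopropane 8 (C5–C4–C3), joined in one Lewis acid (3+2) annulation.
3. Enabling feature: C5 is benzylic to an electron-rich 4-oxygenated 3,5-dimethoxyphenyl ring (donor), and C3, its 1,3-partner across C4, can carry a geminal diester (acceptor, later the CH2OH carbon), so C5–C4–C3 can be stored as a strained three-membered ring; C2–O1 with its aryl ring is a syringaldehyde carbonyl.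
4. Cyclopropane 8 comes from the same aldehyde 2 by Z-selective olefination, reduction, silylation and enantioselective copper-catalysed cyclopropanation, so both halves of the target derive from syringaldehyde.
5. Ring order: cyclopropane (step 6), then the oxolane by ring expansion of that cyclopropane (step 7); no other ring is formed.

Key step: step 7

Remark: locants O1 and C2–C5 are those of the oxolane names of 10–14 (C2 carries the aryl group cis to the C3 substituent, C5 the aryl group trans to the C4 substituent); the ligand antipode in step 6 is assumed to be chosen, by analogy with simple cis-1-arylalkenes, to give the (2R,3R)-cyclopropane.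

**Route**

Step 1
Reactants: 1 syringaldehyde (4-hydroxy-3,5-dimethoxybenzaldehyde)
Product: 2 4-(benzyloxy)-3,5-dimethoxybenzaldehyde
Conditions: BnBr, K2CO3, DMF, 60 °C
Reagents that add atoms: benzyl bromide, BrCc1ccccc1
Why: Williamson ether synthesis on the phenoxide; the benzyl ether keeps the para oxygen as an electron donor and should last until the final hydrogenolysis.

Step 2
Reactants: 2 4-(benzyloxy)-3,5-dimethoxybenzaldehyde
Product: 3 methyl (2Z)-3-[4-(benzyloxy)-3,5-dimethoxyphenyl]prop-2-enoate
Conditions: (CF3CH2O)2P(O)CH2CO2Me, KN(SiMe3)2, 18-crown-6, THF, −78 °C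
Reagents that add atoms: methyl 2-[bis(2,2,2-trifluoroethoxy)phosphoryl]acetate, COC(=O)CP(=O)(OCC(F)(F)F)OCC(F)(F)F
Why: Still–Gennari variant of the Horner–Wadsworth–Emmons olefination, in which the electron-poor phosphonate collapses kinetically through the syn oxaphosphetane to give the Z enoate needed for a cis cyclopropane.

Step 3
Reactants: 3 methyl (2Z)-3-[4-(benzyloxy)-3,5-dimethoxyphenyl]prop-2-enoate
Product: 4 (2Z)-3-[4-(benzyloxy)-3,5-dimethoxyphenyl]prop-2-en-1-ol
Conditions: i-Bu2AlH (2.5 equiv), CH2Cl2, −78 °C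
Reagents that add atoms: none
Why: 1,2-reduction of the enoate by the aluminium hydride at low temperature should leave the Z double bond and the benzyl ether untouched.

Step 4
Reactants: 4 (2Z)-3-[4-(benzyloxy)-3,5-dimethoxyphenyl]prop-2-en-1-ol
Product: 5 {[(2Z)-3-[4-(benzyloxy)-3,5-dimethoxyphenyl]prop-2-en-1-yl]oxy}tri(propan-2-yl)silane
Conditions: i-Pr3SiCl, imidazole, DMF, rt
Reagents that add atoms: chlorotri(propan-2-yl)silane, CC(C)[Si](Cl)(C(C)C)C(C)C
Why: standard silylation of a primary alcohol; the bulky, non-participating silyl ether should suppress oxonium ylide formation in step 6 and neighbouring-group participation in step 7.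

Step 5
Reactants: 6 dimethyl malonate
Product: 7 dimethyl 2-(phenyl-λ3-iodanylidene)propanedioate
Conditions: PhI(OAc)2, KOH, MeCN, 0 °C
Reagents that add atoms: (diacetoxyiodo)benzene, CC(=O)OI(OC(C)=O)c1ccccc1
Why: known condensation of the malonate anion with PhI(OAc)2 to the bench-stable iodonium ylide, a malonyl carbene source that transfers at low temperature.

Step 6
Reactants: 5 {[(2Z)-3-[4-(benzyloxy)-3,5-dimethoxyphenyl]prop-2-en-1-yl]oxy}tri(propan-2-yl)silane; 7 dimethyl 2-(phenyl-λ3-iodanylidene)propanedioate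
Product: 8 dimethyl (2R,3R)-2-[4-(benzyloxy)-3,5-dimethoxyphenyl]-3-({[tri(propan-2-yl)silyl]oxy}methyl)cyclopropane-1,1-dicarboxylate
Conditions: Cu(MeCN)4PF6 (10 mol %), side-arm bis(oxazoline) ligand (12 mol %), 4 Å MS, toluene, 0 °C
Reagents that add atoms: none
Why: copper–bis(oxazoline)-catalysed asymmetric cyclopropanation (carbene transfer from an iodonium ylide) of a cis-1,2-disubstituted aryl alkene; the concerted addition keeps aryl and CH2OSi cis, and the chiral ligand selects the alkene face, which sets both stereocentres together as 2R,3R.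

Step 7
Reactants: 8 dimethyl (2R,3R)-2-[4-(benzyloxy)-3,5-dimethoxyphenyl]-3-({[tri(propan-2-yl)silyl]oxy}methyl)cyclopropane-1,1-dicarboxylate; 2 4-(benzyloxy)-3,5-dimethoxybenzaldehyde
Product: 10 dimethyl (2S,4R,5S)-2,5-bis[4-(benzyloxy)-3,5-dimethoxyphenyl]-4-({[tri(propan-2-yl)silyl]oxy}methyl)oxolane-3,3-dicarboxylate, via oxocarbenium malonate zwitterion 9 (not isolated)
Conditions: AlCl3 (20 mol %), 2 (3 equiv), CH2Cl2, 0 °C to rt
Reagents that add atoms: none
Why: AlCl3 chelates the geminal diester and polarises the C1–C2 bond of 8; the carbonyl oxygen of 2 attacks the benzylic carbon from the rear (SN2-like opening of the three-membered ring) to give zwitterion 9, and the aluminium malonate then adds to the E-oxocarbenium carbon. The closest known reaction type is the Lewis acid catalysed (3+2) annulation of 2-aryl and 2,3-disubstituted cyclopropane-1,1-diesters with aldehydes, which gives 2,5-cis-oxolanes with inversion at the donor carbon. The only ring closed is the oxolane, by C–C bond formation in a formal 5-endo-trig (enolate exo) aldol-type attack on the cationic C=O, a closure that is easy for oxocarbenium ions. C5 (S) is set by inversion of the (2R) donor carbon of 8 and so ends trans to the untouched C4 substituent because 8 is cis; C2 (S in 10, R once one ester is gone) is set in the ring closure, where an envelope transition state with both aryl groups and the C4 side chain pseudo-equatorial should give the 2,5-cis product; C4 (R) is carried over from 8. The step needs stereospecific capture to outrun Lewis acid epimerisation of the cis cyclopropane to its trans isomer: the 4-benzyloxy oxygen is twisted out of conjugation by its two methoxy neighbours, so the aryl donor is only moderately cation-stabilising, and excess aldehyde at low temperature keeps the bimolecular capture fast. Regioselectivity (cleavage of the aryl-bearing C1–C2 bond and not C1–C3) follows from benzylic stabilisation of the developing positive charge.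

Step 8
Reactants: 10 dimethyl (2S,4R,5S)-2,5-bis[4-(benzyloxy)-3,5-dimethoxyphenyl]-4-({[tri(propan-2-yl)silyl]oxy}methyl)oxolane-3,3-dicarboxylate
Product: 11 methyl (2R,3S,4R,5S)-2,5-bis[4-(benzyloxy)-3,5-dimethoxyphenyl]-4-({[tri(propan-2-yl)silyl]oxy}methyl)oxolane-3-carboxylate
Conditions: LiCl, H2O, DMSO, 140 °C
Reagents that add atoms: none
Why: Krapcho dealkoxycarbonylation; the ester enolate left after loss of CO2 should be protonated kinetically from the ring face opposite the two cis aryl groups (C2 adjacent, C5 across the ring), which is the face of the slim CH2 of the C4 side chain, so that the surviving CO2Me ends cis to the C2 aryl group and trans to C4–CH2OSi (3S).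

Step 9
Reactants: 11 methyl (2R,3S,4R,5S)-2,5-bis[4-(benzyloxy)-3,5-dimethoxyphenyl]-4-({[tri(propan-2-yl)silyl]oxy}methyl)oxolane-3-carboxylate
Product: 12 [(2R,3R,4R,5S)-2,5-bis[4-(benzyloxy)-3,5-dimethoxyphenyl]-4-({[tri(propan-2-yl)silyl]oxy}methyl)oxolan-3-yl]methanol
Conditions: LiAlH4, THF, 0 °C
Reagents that add atoms: none
Why: hydride reduction of the ester to the primary alcohol removes the last epimerisable centre; silyl ether, benzyl ethers and ring ethers are inert to LiAlH4.

Step 10
Reactants: 12 [(2R,3R,4R,5S)-2,5-bis[4-(benzyloxy)-3,5-dimethoxyphenyl]-4-({[tri(propan-2-yl)silyl]oxy}methyl)oxolan-3-yl]methanol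
Product: 13 [(2R,3R,4R,5S)-2,5-bis[4-(benzyloxy)-3,5-dimethoxyphenyl]oxolane-3,4-diyl]dimethanol
Conditions: Bu4NF, THF, rt
Reagents that add atoms: none
Why: fluoride-induced cleavage of the silyl ether, driven by the Si–F bond; no stereocentre is touched.

Step 11
Reactants: 13 [(2R,3R,4R,5S)-2,5-bis[4-(benzyloxy)-3,5-dimethoxyphenyl]oxolane-3,4-diyl]dimethanol
Product: 14 [(2R,3R,4R,5S)-2,5-bis(4-hydroxy-3,5-dimethoxyphenyl)oxolane-3,4-diyl]dimethanol
Conditions: H2 (1 atm), Pd/C, EtOAc–MeOH, rt
Reagents that add atoms: none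
Why: hydrogenolysis of the two aryl benzyl ethers, which should cleave much faster than the ring benzylic C–O bonds under neutral conditions, so the reaction is stopped once two benzyl groups are gone.

**Compound list**

1 | syringaldehyde (4-hydroxy-3,5-dimethoxybenzaldehyde) | COc1cc(C=O)cc(OC)c1O | starting material
2 | 4-(benzyloxy)-3,5-dimethoxybenzaldehyde | COc1cc(C=O)cc(OC)c1OCc1ccccc1 | intermediate
3 | methyl (2Z)-3-[4-(benzyloxy)-3,5-dimethoxyphenyl]prop-2-enoate | COC(=O)/C=C\c1cc(OC)c(OCc2ccccc2)c(OC)c1 | intermediate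
4 | (2Z)-3-[4-(benzyloxy)-3,5-dimethoxyphenyl]prop-2-en-1-ol | OC/C=C\c1cc(OC)c(OCc2ccccc2)c(OC)c1 | intermediate
5 | {[(2Z)-3-[4-(benzyloxy)-3,5-dimethoxyphenyl]prop-2-en-1-yl]oxy}tri(propan-2-yl)silane | CC(C)[Si](OC/C=C\c1cc(OC)c(OCc2ccccc2)c(OC)c1)(C(C)C)C(C)C | intermediate
6 | dimethyl malonate | COC(=O)CC(=O)OC | starting material
7 | dimethyl 2-(phenyl-λ3-iodanylidene)propanedioate | COC(=O)C(=Ic1ccccc1)C(=O)OC | intermediate
8 | dimethyl (2R,3R)-2-[4-(benzyloxy)-3,5-dimethoxyphenyl]-3-({[tri(propan-2-yl)silyl]oxy}methyl)cyclopropane-1,1-dicarboxylate | COC(=O)C1(C(=O)OC)[C@@H](c2cc(OC)c(OCc3ccccc3)c(OC)c2)[C@H]1CO[Si](C(C)C)(C(C)C)C(C)C | intermediate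
9 | oxocarbenium malonate zwitterion (aluminium-bound malonate; E-oxocarbenium on the former donor carbon) | COC(=O)[C-](C(=O)OC)[C@H](CO[Si](C(C)C)(C(C)C)C(C)C)[C@@H](c1cc(OC)c(OCc2ccccc2)c(OC)c1)/[O+]=C/c1cc(OC)c(OCc2ccccc2)c(OC)c1 | intermediate
10 | dimethyl (2S,4R,5S)-2,5-bis[4-(benzyloxy)-3,5-dimethoxyphenyl]-4-({[tri(propan-2-yl)silyl]oxy}methyl)oxolane-3,3-dicarboxylate | COc1cc([C@H]2O[C@@H](c3cc(OC)c(OCc4ccccc4)c(OC)c3)C(C(=O)OC)(C(=O)OC)[C@@H]2CO[Si](C(C)C)(C(C)C)C(C)C)cc(OC)c1OCc1ccccc1 | intermediate
11 | methyl (2R,3S,4R,5S)-2,5-bis[4-(benzyloxy)-3,5-dimethoxyphenyl]-4-({[tri(propan-2-yl)silyl]oxy}methyl)oxolane-3-carboxylate | COc1cc([C@H]2O[C@@H](c3cc(OC)c(OCc4ccccc4)c(OC)c3)[C@@H](C(=O)OC)[C@@H]2CO[Si](C(C)C)(C(C)C)C(C)C)cc(OC)c1OCc1ccccc1 | intermediate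
12 | [(2R,3R,4R,5S)-2,5-bis[4-(benzyloxy)-3,5-dimethoxyphenyl]-4-({[tri(propan-2-yl)silyl]oxy}methyl)oxolan-3-yl]methanol | COc1cc([C@H]2O[C@@H](c3cc(OC)c(OCc4ccccc4)c(OC)c3)[C@@H](CO)[C@@H]2CO[Si](C(C)C)(C(C)C)C(C)C)cc(OC)c1OCc1ccccc1 | intermediate
13 | [(2R,3R,4R,5S)-2,5-bis[4-(benzyloxy)-3,5-dimethoxyphenyl]oxolane-3,4-diyl]dimethanol | COc1cc([C@H]2O[C@@H](c3cc(OC)c(OCc4ccccc4)c(OC)c3)[C@@H](CO)[C@@H]2CO)cc(OC)c1OCc1ccccc1 | intermediate
14 | [(2R,3R,4R,5S)-2,5-bis(4-hydroxy-3,5-dimethoxyphenyl)oxolane-3,4-diyl]dimethanol | COc1cc([C@H]2O[C@@H](c3cc(OC)c(O)c(OC)c3)[C@@H](CO)[C@@H]2CO)cc(OC)c1O | target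

**Step count and risks**

Total step count: 11 (ten on the main line plus the one-step preparation of ylide 7).
Longest linear sequence: 10 steps (1 → 2 → 3 → 4 → 5 → 8 → 10 → 11 → 12 → 13 → 14).

Steps most likely to fail:

1. Step 8. The process at risk is the facial selectivity of the protonation of the C3 ester enolate, which has a substituent on each face (C2 aryl above, C4 side chain below), together with epimerisation of C3 at 140 °C toward the isomer with the ester trans to the C2 aryl group. The fallback sets out from 10 and comes back at 11. The Krapcho product is taken on as the unseparated mixture of 11 and its C3 epimer, methyl (2R,3R,4R,5S)-2,5-bis[4-(benzyloxy)-3,5-dimethoxyphenyl]-4-({[tri(propan-2-yl)silyl]oxy}methyl)oxolane-3-carboxylate F1. The mixture is deprotonated with LiN(i-Pr)2 in THF at −78 °C to the single lithium ester enolate of 11 F2. This enolate is protonated at −78 °C with the bulky acid 2,6-di-tert-butyl-4-methylphenol, which at that temperature should approach only from the face away from both aryl groups and so deliver 11 irreversibly; any remaining F1 is separated and put through the same cycle again.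

2. Step 7. The process at risk is Lewis acid-induced ring opening and re-closure of the cis cyclopropane to its trans isomer before the aldehyde attacks, which would erode the transfer of configuration to C5; capture may also be slow next to the bulky silyl ether. The fallback sets out from 8 and comes back at 10, and builds the same two bonds in two stages. Aldehyde 2 is reduced (NaBH4, MeOH) to [4-(benzyloxy)-3,5-dimethoxyphenyl]methanol F3, a much stronger oxygen nucleophile than the aldehyde. Cu(OTf)2-catalysed ring opening of 8 by F3 (CH2Cl2, 0 °C) should give, with inversion at the benzylic carbon, dimethyl 2-[(1S,2R)-1-[4-(benzyloxy)-3,5-dimethoxyphenyl]-1-{[4-(benzyloxy)-3,5-dimethoxyphenyl]methoxy}-3-{[tri(propan-2-yl)silyl]oxy}propan-2-yl]propanedioate F4. DDQ (CH2Cl2, 4 Å MS, 0 °C) then abstracts hydride from the less hindered ArCH2–O position of F4 and regenerates oxocarbenium malonate 9, which closes to 10 (oxidative benzylic C–H cleavage with intramolecular malonate capture, a cross-dehydrogenative coupling).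

3. Step 6. The process at risk is incomplete enantiofacial discrimination on this cis alkene, and diversion of the copper carbenoid to the ether oxygen or the electron-rich arene. The fallback sets out from 5 and comes back at 8. Cyclopropanation of 5 with dimethyl diazomalonate and Rh2(esp)2 (dirhodium bis(α,α,α′,α′-tetramethyl-1,3-benzenedipropionate), CH2Cl2, rt) is stereospecific for the cis relation but gives the racemate, that is 8 together with its enantiomer, dimethyl (2S,3S)-2-[4-(benzyloxy)-3,5-dimethoxyphenyl]-3-({[tri(propan-2-yl)silyl]oxy}methyl)cyclopropane-1,1-dicarboxylate F5. Compound 8 is then obtained by preparative HPLC on a chiral stationary phase.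

**Further compounds**

F1 | step 8 | methyl (2R,3R,4R,5S)-2,5-bis[4-(benzyloxy)-3,5-dimethoxyphenyl]-4-({[tri(propan-2-yl)silyl]oxy}methyl)oxolane-3-carboxylate | COc1cc([C@H]2O[C@@H](c3cc(OC)c(OCc4ccccc4)c(OC)c3)[C@H](C(=O)OC)[C@@H]2CO[Si](C(C)C)(C(C)C)C(C)C)cc(OC)c1OCc1ccccc1
F2 | step 8 | lithium ester enolate of 11 | COc1cc([C@H]2O[C@@H](c3cc(OC)c(OCc4ccccc4)c(OC)c3)C(=C(OC)[O-])[C@@H]2CO[Si](C(C)C)(C(C)C)C(C)C)cc(OC)c1OCc1ccccc1.[Li+]
F3 | step 7 | [4-(benzyloxy)-3,5-dimethoxyphenyl]methanol | COc1cc(CO)cc(OC)c1OCc1ccccc1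
F4 | step 7 | dimethyl 2-[(1S,2R)-1-[4-(benzyloxy)-3,5-dimethoxyphenyl]-1-{[4-(benzyloxy)-3,5-dimethoxyphenyl]methoxy}-3-{[tri(propan-2-yl)silyl]oxy}propan-2-yl]propanedioate | COC(=O)C(C(=O)OC)[C@H](CO[Si](C(C)C)(C(C)C)C(C)C)[C@@H](c1cc(OC)c(OCc2ccccc2)c(OC)c1)OCc1cc(OC)c(OCc2ccccc2)c(OC)c1
F5 | step 6 | dimethyl (2S,3S)-2-[4-(benzyloxy)-3,5-dimethoxyphenyl]-3-({[tri(propan-2-yl)silyl]oxy}methyl)cyclopropane-1,1-dicarboxylate | COC(=O)C1(C(=O)OC)[C@H](c2cc(OC)c(OCc3ccccc3)c(OC)c2)[C@@H]1CO[Si](C(C)C)(C(C)C)C(C)C
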